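**Plan**

1. The retrosynthesis cuts ring A first, at C2–C3 and C5–C6 (ether carbon = C4), into dimethyl 3-oxoglutarate (C2–C1–C6) and an aryloxymalonate (C3–C4–C5). The malonate C4–O bond is then cut back to the B–G hexamer phenol, an SN2 at sp3 carbon.
2. The O-methylated hexamer is cut at its five diaryl ether bonds, each between a hindered oxygen and an unhindered carbon: E6–O–F1 (fragment union), D4–O–E1 and C6–O–D1 (SNAr), B4–O–C1 and F4–O–G1 (one Chan–Lam ether that serves as both the B–C and the F–G unit).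
3. Forward: ring B (bromine masks its C1 hydroxyl) is joined to ring C; formylation and Baeyer–Villiger oxidation give the ring C phenol; two SNAr/Baeyer–Villiger rounds add rings D and E; Chan–Lam union with the F–G boronic acid; Br to OH; malonate; ring A is built last and de novo; ester removal and global demethylation finish.
4. Enabling feature: in ring A the ether carbon C4 lies between the hydroxylated carbons C3 and C5, the pattern of a malonyl carbon between two acyl carbons, while C2–C1(OH)–C6 map onto an acetonedicarboxylate.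
5. Stereochemistry: the target has no stereocentre, so nothing has to be set or preserved.

Key step: step 12

Lettering: rings run A to G from the phloroglucinol end. In rings B, D, F and G, C1 carries the oxygen towards the lower-lettered ring and C4 is para to it. In rings C and E, C1 carries the oxygen towards the lower ring and C6 the oxygen towards the higher ring.

Assumption: 4-fluoro-2,6-dimethoxybenzaldehyde and 2-fluoro-4,6-dimethoxybenzaldehyde are taken as purchasable; each would otherwise be one formylation step from 1-fluoro-3,5-dimethoxybenzene.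

**Route**

Step 1
Reactants: 1 4-bromo-2,6-dimethoxyphenol; 2 3,4,5-trimethoxyphenylboronic acid
Product: 3 5-bromo-1,3-dimethoxy-2-(3,4,5-trimethoxyphenoxy)benzene
Conditions: Cu(OAc)2 (0.3 equiv), pyridine, 4 Å MS, O2 (1 atm), CH2Cl2, rt
Reagents that add atoms: none
Why: A Chan–Lam–Evans oxidative coupling joins the hindered phenol oxygen to the unhindered arylboronic acid at room temperature, tolerates the two flanking methoxy groups and leaves the aryl bromide untouched as the masked C1 hydroxyl of ring B and as the handle for step 8.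

Step 2
Reactants: 3 5-bromo-1,3-dimethoxy-2-(3,4,5-trimethoxyphenoxy)benzene
Product: 5 6-(4-bromo-2,6-dimethoxyphenoxy)-2,3,4-trimethoxybenzaldehyde, via iminium chloride 4 (not isolated)
Conditions: POCl3, DMF, 0 to 70 °C; then H2O, rt
Reagents that add atoms: N,N-dimethylformamide, CN(C)C=O; water, O
Why: Vilsmeier–Haack formylation should take one of the two equivalent free positions of the trimethoxyphenyl ring, which are ortho to the aryloxy group, ortho to one methoxy and para to another, whereas the free positions of the brominated ring have the aryloxy group meta and a deactivating bromine beside them.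

Step 3
Reactants: 5 6-(4-bromo-2,6-dimethoxyphenoxy)-2,3,4-trimethoxybenzaldehyde
Product: 7 6-(4-bromo-2,6-dimethoxyphenoxy)-2,3,4-trimethoxyphenol (B–C phenol), via aryl formate 6 (not isolated)
Conditions: mCPBA, CH2Cl2, 0 °C to rt; then K2CO3 (cat.), MeOH, rt
Reagents that add atoms: mCPBA (3-chloroperoxybenzoic acid), OOC(=O)c1cccc(Cl)c1
Why: Baeyer–Villiger oxidation of the electron-rich aldehyde (Dakin-type) migrates the trioxygenated aryl group to give the formate, and base-catalysed methanolysis frees the phenol at C6 of ring C.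

Step 4
Reactants: 7 6-(4-bromo-2,6-dimethoxyphenoxy)-2,3,4-trimethoxyphenol; 8 4-fluoro-2,6-dimethoxybenzaldehyde
Product: 9 4-{[6-(4-bromo-2,6-dimethoxyphenoxy)-2,3,4-trimethoxyphenyl]oxy}-2,6-dimethoxybenzaldehyde (B–D aldehyde)
Conditions: Cs2CO3, DMSO, 110 °C, Ar
Reagents that add atoms: none
Why: Nucleophilic aromatic substitution (SNAr): the fluorine of 8 is para to the formyl group, meta to both methoxy groups and sterically open, so the hindered phenoxide of 7 displaces it and the formyl group marks the carbon that becomes C4–O of ring D.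

Step 5
Reactants: 9 B–D aldehyde
Product: 11 4-{[6-(4-bromo-2,6-dimethoxyphenoxy)-2,3,4-trimethoxyphenyl]oxy}-2,6-dimethoxyphenol (B–D phenol), via aryl formate 10 (not isolated)
Conditions: mCPBA, CH2Cl2, 0 °C to rt; then K2CO3 (cat.), MeOH, rt
Reagents that add atoms: mCPBA (3-chloroperoxybenzoic acid), OOC(=O)c1cccc(Cl)c1
Why: Baeyer–Villiger oxidation (Dakin-type) as in step 3, in which the 4-aryloxy-2,6-dimethoxyphenyl group migrates readily and methanolysis of the formate gives the hindered C4 phenol of ring D.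

Step 6
Reactants: 11 B–D phenol; 12 2-fluoro-4,6-dimethoxybenzaldehyde
Product: 13 2-(4-{[6-(4-bromo-2,6-dimethoxyphenoxy)-2,3,4-trimethoxyphenyl]oxy}-2,6-dimethoxyphenoxy)-4,6-dimethoxybenzaldehyde (B–E aldehyde)
Conditions: Cs2CO3, DMSO, 110 °C, Ar
Reagents that add atoms: none
Why: SNAr at the fluorine ortho to the formyl group of 12, again meta to both methoxy groups, joins the hindered ring D oxygen to C1 of ring E and places the formyl group on the future C6–O carbon.

Step 7
Reactants: 13 B–E aldehyde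
Product: 15 2-(4-{[6-(4-bromo-2,6-dimethoxyphenoxy)-2,3,4-trimethoxyphenyl]oxy}-2,6-dimethoxyphenoxy)-4,6-dimethoxyphenol (B–E phenol), via aryl formate 14 (not isolated)
Conditions: mCPBA, CH2Cl2, 0 °C to rt; then K2CO3 (cat.), MeOH, rt
Reagents that add atoms: mCPBA (3-chloroperoxybenzoic acid), OOC(=O)c1cccc(Cl)c1
Why: Baeyer–Villiger oxidation (Dakin-type) as in steps 3 and 5 turns the formyl group into the C6 phenol of ring E.

Step 8
Reactants: 3 5-bromo-1,3-dimethoxy-2-(3,4,5-trimethoxyphenoxy)benzene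
Product: 18 [3,5-dimethoxy-4-(3,4,5-trimethoxyphenoxy)phenyl]boronic acid (F–G boronic acid), via aryllithium 16 (not isolated), via lithium aryltriisopropoxyborate 17 (not isolated)
Conditions: n-BuLi, THF, −78 °C; B(OiPr)3, −78 °C to rt; then aq. HCl
Reagents that add atoms: triisopropyl borate, CC(C)OB(OC(C)C)OC(C)C; water, O
Why: Bromine–lithium exchange at −78 °C is faster than ortho-metalation of the methoxyarenes, and borate trapping of the aryllithium followed by acid hydrolysis is the standard route to an arylboronic acid, so the same ether 3 also supplies the F–G unit.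

Step 9
Reactants: 15 B–E phenol; 18 F–G boronic acid
Product: 19 B–G hexamer bromide (15 carrying the 3,5-dimethoxy-4-(3,4,5-trimethoxyphenoxy)phenyl group on its phenol oxygen)
Conditions: Cu(OAc)2 (0.3 equiv), pyridine, 4 Å MS, O2 (1 atm), CH2Cl2, rt
Reagents that add atoms: none
Why: Chan–Lam–Evans coupling as in step 1 unites the hindered ring E phenol with the unhindered boron-bearing C1 of ring F, and the ring B bromide is inert under these conditions.

Step 10
Reactants: 19 B–G hexamer bromide
Product: 20 B–G hexamer phenol (19 with OH in place of Br at C1 of ring B)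
Conditions: Pd2(dba)3 (cat.), tBuXPhos (cat.), KOH, 1,4-dioxane/H2O, 100 °C; then aq. HCl
Reagents that add atoms: potassium hydroxide, [K+].[OH-]
Why: Palladium-catalysed hydroxylation of an unhindered, electron-rich aryl bromide with hydroxide (Buchwald–Hartwig-type C–O coupling with a bulky biarylphosphine) unmasks the single free phenol, and the methyl and diaryl ethers are stable to aqueous KOH.

Step 11
Reactants: 20 B–G hexamer phenol; 21 dimethyl chloromalonate
Product: 22 dimethyl 2-(B–G hexamer aryloxy)malonate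
Conditions: K2CO3, acetone, 56 °C
Reagents that add atoms: none
Why: Williamson-type SN2 alkylation of the unhindered phenoxide by the doubly activated secondary chloride forms the sp3 C–O bond of the future ring A ether carbon, so no hindered aryl C–O coupling is needed at that position.

Step 12
Reactants: 22 dimethyl 2-(B–G hexamer aryloxy)malonate; 23 dimethyl 3-oxoglutarate
Product: 25 dimethyl 2,4,6-trihydroxy-5-(B–G hexamer aryloxy)benzene-1,3-dicarboxylate, via 3,5-dioxoheptanedioate 24 (not isolated)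
Conditions: 23 (3 equiv), NaOMe (6 equiv), MeOH, 65 °C; then toluene, 110 °C with distillation of MeOH; then aq. HCl
Reagents that add atoms: none
Why: Proposed new method: a 2-aryloxymalonate has not been used as the three-carbon bis-electrophile in the alkoxide-mediated Claisen–Dieckmann [3+3] condensation of malonic esters with acetonedicarboxylic esters to phloroglucinol dicarboxylates, which, with the base-induced cyclization of 3,5-dioxoheptanedioates, is the closest known reaction type. The sodium enolate of 23, the more acidic partner, is C-acylated by one ester group of 22, which the alpha-aryloxy group activates inductively, and loss of methoxide gives 24 as a stabilised enolate. The remaining methylene carbon of 24 then attacks the second malonate-derived ester in a 6-exo-trig Dieckmann closure that forms ring A, and loss of methoxide followed by enolisation of the cyclohexanetrione gives the arene; no stereocentre is created. The step needs C-acylation to win over O-acylation (pyranone formation) and over head-to-tail Claisen adducts of the malonate carbanion; all of these are reversible in NaOMe, and only the pathway that places the ArO–CH carbon between the two new carbonyls can lose its last hydrogen and aromatise, so the phenoxide of 25 is the single thermodynamic sink. Self-condensation of 23 is met by using it in excess, and the methyl ester/methoxide pairing rules out ester scrambling.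

Step 13
Reactants: 25 dimethyl 2,4,6-trihydroxy-5-(B–G hexamer aryloxy)benzene-1,3-dicarboxylate
Product: 27 2-(B–G hexamer aryloxy)benzene-1,3,5-triol, via diacid 26 (not isolated)
Conditions: KOH, H2O/MeOH (degassed), 80 °C; then aq. HCl, 60 °C, Ar
Reagents that add atoms: none
Why: Saponification of the two salicylate-type esters and acidification give the diacid, and 2,4,6-trihydroxybenzoic acids lose CO2 on gentle warming in acid because ipso-protonation of the phloroglucinol ring is easy, which leaves ring A as the free triol.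

Step 14
Reactants: 27 2-(B–G hexamer aryloxy)benzene-1,3,5-triol
Product: 28 CNP0351377.0
Conditions: BBr3 (excess), CH2Cl2, −78 °C to rt; then H2O
Reagents that add atoms: none
Why: BBr3 cleaves aryl methyl ethers by bromide attack on the boron-complexed methyl group and leaves diaryl ether bonds intact, so all fourteen methoxy groups should become hydroxyls on aqueous work-up.

**Compound list**

1 | 4-bromo-2,6-dimethoxyphenol | COc1cc(Br)cc(OC)c1O | starting material
2 | 3,4,5-trimethoxyphenylboronic acid | COc1cc(B(O)O)cc(OC)c1OC | starting material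
3 | 5-bromo-1,3-dimethoxy-2-(3,4,5-trimethoxyphenoxy)benzene | COc1cc(Br)cc(OC)c1Oc1cc(OC)c(OC)c(OC)c1 | intermediate
4 | N-{[6-(4-bromo-2,6-dimethoxyphenoxy)-2,3,4-trimethoxyphenyl]methylidene}-N-methylmethanaminium chloride | C[N+](C)=Cc1c(Oc2c(OC)cc(Br)cc2OC)cc(OC)c(OC)c1OC.[Cl-] | intermediate
5 | 6-(4-bromo-2,6-dimethoxyphenoxy)-2,3,4-trimethoxybenzaldehyde | O=Cc1c(Oc2c(OC)cc(Br)cc2OC)cc(OC)c(OC)c1OC | intermediate
6 | 6-(4-bromo-2,6-dimethoxyphenoxy)-2,3,4-trimethoxyphenyl formate | O=COc1c(Oc2c(OC)cc(Br)cc2OC)cc(OC)c(OC)c1OC | intermediate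
7 | 6-(4-bromo-2,6-dimethoxyphenoxy)-2,3,4-trimethoxyphenol (B–C phenol) | Oc1c(Oc2c(OC)cc(Br)cc2OC)cc(OC)c(OC)c1OC | intermediate
8 | 4-fluoro-2,6-dimethoxybenzaldehyde | COc1cc(F)cc(OC)c1C=O | starting material
9 | 4-{[6-(4-bromo-2,6-dimethoxyphenoxy)-2,3,4-trimethoxyphenyl]oxy}-2,6-dimethoxybenzaldehyde (B–D aldehyde) | O=Cc1c(OC)cc(Oc2c(Oc3c(OC)cc(Br)cc3OC)cc(OC)c(OC)c2OC)cc1OC | intermediate
10 | 4-{[6-(4-bromo-2,6-dimethoxyphenoxy)-2,3,4-trimethoxyphenyl]oxy}-2,6-dimethoxyphenyl formate | O=COc1c(OC)cc(Oc2c(Oc3c(OC)cc(Br)cc3OC)cc(OC)c(OC)c2OC)cc1OC | intermediate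
11 | 4-{[6-(4-bromo-2,6-dimethoxyphenoxy)-2,3,4-trimethoxyphenyl]oxy}-2,6-dimethoxyphenol (B–D phenol) | Oc1c(OC)cc(Oc2c(Oc3c(OC)cc(Br)cc3OC)cc(OC)c(OC)c2OC)cc1OC | intermediate
12 | 2-fluoro-4,6-dimethoxybenzaldehyde | COc1cc(F)c(C=O)c(OC)c1 | starting material
13 | 2-(4-{[6-(4-bromo-2,6-dimethoxyphenoxy)-2,3,4-trimethoxyphenyl]oxy}-2,6-dimethoxyphenoxy)-4,6-dimethoxybenzaldehyde (B–E aldehyde) | O=Cc1c(Oc2c(OC)cc(Oc3c(Oc4c(OC)cc(Br)cc4OC)cc(OC)c(OC)c3OC)cc2OC)cc(OC)cc1OC | intermediate
14 | 2-(4-{[6-(4-bromo-2,6-dimethoxyphenoxy)-2,3,4-trimethoxyphenyl]oxy}-2,6-dimethoxyphenoxy)-4,6-dimethoxyphenyl formate | O=COc1c(Oc2c(OC)cc(Oc3c(Oc4c(OC)cc(Br)cc4OC)cc(OC)c(OC)c3OC)cc2OC)cc(OC)cc1OC | intermediate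
15 | 2-(4-{[6-(4-bromo-2,6-dimethoxyphenoxy)-2,3,4-trimethoxyphenyl]oxy}-2,6-dimethoxyphenoxy)-4,6-dimethoxyphenol (B–E phenol) | Oc1c(Oc2c(OC)cc(Oc3c(Oc4c(OC)cc(Br)cc4OC)cc(OC)c(OC)c3OC)cc2OC)cc(OC)cc1OC | intermediate
16 | [3,5-dimethoxy-4-(3,4,5-trimethoxyphenoxy)phenyl]lithium | [Li]c1cc(OC)c(Oc2cc(OC)c(OC)c(OC)c2)c(OC)c1 | intermediate
17 | lithium [3,5-dimethoxy-4-(3,4,5-trimethoxyphenoxy)phenyl]tri(propan-2-yloxy)borate | [Li+].CC(C)O[B-](OC(C)C)(OC(C)C)c1cc(OC)c(Oc2cc(OC)c(OC)c(OC)c2)c(OC)c1 | intermediate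
18 | [3,5-dimethoxy-4-(3,4,5-trimethoxyphenoxy)phenyl]boronic acid (F–G boronic acid) | OB(O)c1cc(OC)c(Oc2cc(OC)c(OC)c(OC)c2)c(OC)c1 | intermediate
19 | B–G hexamer bromide: 15 with its phenol oxygen bonded to C1 of the 3,5-dimethoxy-4-(3,4,5-trimethoxyphenoxy)phenyl group; bromine at C1 of ring B | COc1cc(Oc2c(OC)cc(Oc3c(Oc4c(OC)cc(Oc5c(Oc6c(OC)cc(Br)cc6OC)cc(OC)c(OC)c5OC)cc4OC)cc(OC)cc3OC)cc2OC)cc(OC)c1OC | intermediate
20 | B–G hexamer phenol: 19 with OH in place of Br (fourteen methoxy groups, free OH at C1 of ring B) | COc1cc(Oc2c(OC)cc(Oc3c(Oc4c(OC)cc(Oc5c(Oc6c(OC)cc(O)cc6OC)cc(OC)c(OC)c5OC)cc4OC)cc(OC)cc3OC)cc2OC)cc(OC)c1OC | intermediate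
21 | dimethyl chloromalonate (dimethyl 2-chloropropanedioate) | COC(=O)C(Cl)C(=O)OC | starting material
22 | dimethyl 2-(B–G hexamer aryloxy)malonate: 20 O-alkylated with CH(CO2Me)2 | COC(=O)C(C(=O)OC)Oc1cc(OC)c(Oc2cc(OC)c(OC)c(OC)c2Oc2cc(OC)c(Oc3cc(OC)cc(OC)c3Oc3cc(OC)c(Oc4cc(OC)c(OC)c(OC)c4)c(OC)c3)c(OC)c2)c(OC)c1 | intermediate
23 | dimethyl 3-oxoglutarate (dimethyl 3-oxopentanedioate) | COC(=O)CC(=O)CC(=O)OC | starting material
24 | dimethyl 2-(B–G hexamer aryloxy)-4-(methoxycarbonyl)-3,5-dioxoheptanedioate | COC(=O)CC(=O)C(C(=O)OC)C(=O)C(C(=O)OC)Oc1cc(OC)c(Oc2cc(OC)c(OC)c(OC)c2Oc2cc(OC)c(Oc3cc(OC)cc(OC)c3Oc3cc(OC)c(Oc4cc(OC)c(OC)c(OC)c4)c(OC)c3)c(OC)c2)c(OC)c1 | intermediate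
25 | dimethyl 2,4,6-trihydroxy-5-(B–G hexamer aryloxy)benzene-1,3-dicarboxylate | COC(=O)c1c(O)c(C(=O)OC)c(O)c(Oc2cc(OC)c(Oc3cc(OC)c(OC)c(OC)c3Oc3cc(OC)c(Oc4cc(OC)cc(OC)c4Oc4cc(OC)c(Oc5cc(OC)c(OC)c(OC)c5)c(OC)c4)c(OC)c3)c(OC)c2)c1O | intermediate
26 | 2,4,6-trihydroxy-5-(B–G hexamer aryloxy)benzene-1,3-dicarboxylic acid | OC(=O)c1c(O)c(C(=O)O)c(O)c(Oc2cc(OC)c(Oc3cc(OC)c(OC)c(OC)c3Oc3cc(OC)c(Oc4cc(OC)cc(OC)c4Oc4cc(OC)c(Oc5cc(OC)c(OC)c(OC)c5)c(OC)c4)c(OC)c3)c(OC)c2)c1O | intermediate
27 | 2-(B–G hexamer aryloxy)benzene-1,3,5-triol (tetradeca-O-methyl ether of the target) | Oc1cc(O)c(Oc2cc(OC)c(Oc3cc(OC)c(OC)c(OC)c3Oc3cc(OC)c(Oc4cc(OC)cc(OC)c4Oc4cc(OC)c(Oc5cc(OC)c(OC)c(OC)c5)c(OC)c4)c(OC)c3)c(OC)c2)c(O)c1 | intermediate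
28 | CNP0351377.0 (heptameric phloroglucinol aryl ether with seventeen free hydroxyls) | Oc1cc(O)c(Oc2cc(O)c(Oc3cc(O)c(O)c(O)c3Oc3cc(O)c(Oc4cc(O)cc(O)c4Oc4cc(O)c(Oc5cc(O)c(O)c(O)c5)c(O)c4)c(O)c3)c(O)c2)c(O)c1 | target

**Count and risks**

Total steps: 14. Longest linear sequence: 13 steps (from 1 through steps 1–7 and 9–14; step 8 is the side branch from 3).

Steps most likely to fail:

Step 12 (key step). Methoxide may park 22 as its enolate, whose ester groups then resist acylation. It may also strip a methoxycarbonyl group from 22 at the temperature needed, and self-condensation of 23 may use up the nucleophile before the Dieckmann closure. The fallback uses known chemistry and brings ring A in intact instead of building it. It sets out from 20: an Ullmann ether synthesis with commercial 2-iodo-1,3,5-trimethoxybenzene (CuI (copper iodide), picolinic acid, K3PO4, DMSO, 100 °C) should give the heptadeca-O-methyl ether of the target F1, and BBr3 in CH2Cl2 then cleaves all seventeen methyl ethers, so the route is rejoined at 28.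

Step 9. Transmetalation of the bulky, electron-rich dimer boronic acid to copper may be slow, so that its protodeboronation and oxidation outrun ether formation at the doubly ortho-substituted phenol. The fallback sets out from 15 and grows the chain ring by ring. SNAr with 8 (Cs2CO3, DMSO, 110 °C) should give the B–F pentamer aldehyde F2. Baeyer–Villiger oxidation with mCPBA gives the B–F pentamer aryl formate F3, and methanolysis gives the B–F pentamer phenol F4. This is then arylated with the cheap boronic acid 2 in excess under the conditions of step 1 (the phenol is of the same 2,6-dimethoxy class as 1), coming back at 19.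

Step 2. Site selectivity may be lost through formylation spilling onto the brominated ring, or the reaction may stall at the doubly flanked position. The fallback sets out from 1 and fixes the position by the leaving group. SNAr of 1 (Cs2CO3, DMSO, 120 °C) on 6-fluoro-2,3,4-trimethoxybenzaldehyde F5 comes back at 5. F5 would be made by Vilsmeier–Haack formylation of 5-fluoro-1,2,3-trimethoxybenzene, whose two free positions are equivalent. Compound 3 is then needed only for step 8.

**Further compounds**

F1 | step 12 | heptadeca-O-methyl ether of the target (ring A as the 2,4,6-trimethoxyphenyl ether of 20) | COc1cc(OC)c(Oc2cc(OC)c(Oc3cc(OC)c(OC)c(OC)c3Oc3cc(OC)c(Oc4cc(OC)cc(OC)c4Oc4cc(OC)c(Oc5cc(OC)c(OC)c(OC)c5)c(OC)c4)c(OC)c3)c(OC)c2)c(OC)c1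
F2 | step 9 | B–F pentamer aldehyde (15 carrying a 4-formyl-3,5-dimethoxyphenyl group on its phenol oxygen) | O=Cc1c(OC)cc(Oc2c(Oc3c(OC)cc(Oc4c(Oc5c(OC)cc(Br)cc5OC)cc(OC)c(OC)c4OC)cc3OC)cc(OC)cc2OC)cc1OC
F3 | step 9 | B–F pentamer aryl formate (F2 with OCHO in place of CHO) | O=COc1c(OC)cc(Oc2c(Oc3c(OC)cc(Oc4c(Oc5c(OC)cc(Br)cc5OC)cc(OC)c(OC)c4OC)cc3OC)cc(OC)cc2OC)cc1OC
F4 | step 9 | B–F pentamer phenol (F2 with OH in place of CHO) | Oc1c(OC)cc(Oc2c(Oc3c(OC)cc(Oc4c(Oc5c(OC)cc(Br)cc5OC)cc(OC)c(OC)c4OC)cc3OC)cc(OC)cc2OC)cc1OC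
F5 | step 2 | 6-fluoro-2,3,4-trimethoxybenzaldehyde | O=Cc1c(F)cc(OC)c(OC)c1OC
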